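Beside the delta run the flask looks nearly the same: both hold 45 mM of starting material, 180 mM of coupling partner and 50 µM of free catalyst, and they differ in impurity, 38 µM in delta against 25 µM in the flask.

| flask | starting material | coupling partner | free catalyst | impurity | remark |
|---|---|---|---|---|---|
| theta | 63 mM | 180 mM | 50 µM | 25 µM | run made earlier |
| eta | 99 mM | 180 mM | 50 µM | 25 µM | run made earlier |
| delta | 45 mM | 180 mM | 50 µM | 38 µM | run made earlier |
| flask | 45 mM | 180 mM | 50 µM | 25 µM |  |

| run | time / min | target / % |
|---|---|---|
| theta | 2.00 | 2.7 |
| theta | 4.00 | 5.1 |
| theta | 6.00 | 6.4 |
| theta | 8.00 | 7.4 |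
| theta | 10.0 | 10.5 |
| eta | 0.833 | 1.7 |
| eta | 2.50 | 1.3 |
| eta | 4.00 | 4.0 |
| eta | 6.00 | 6.4 |
| eta | 10.0 | 10.3 |
| delta | 0.833 | 1.2 |
| delta | 2.50 | 2.2 |
| delta | 4.00 | 3.2 |
| delta | 6.00 | 4.6 |
| delta | 10.0 | 6.3 |

(each reading ± 1 percentage point)

- the earlier runs were read with a standard deviation of 1 percentage point
- no earlier run changes the charge of free catalyst; that part of a forecast is a guess
- no earlier run changes the charge of coupling partner; that part of a forecast is a guess

1. factor on the rate of making target when 20% of the starting material are converted if coupling partner is charged twice over
2. factor on the rate when 20% of the starting material are converted if free catalyst is charged at 500 µM instead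

The theta and eta runs carry the flask's impurity. Although their charges of starting material differ, at 10.0 min they read 10.5% and 10.3%, so percent conversion does not follow that charge, the mark of first order in starting material, and we expect the flask to follow them. Delta reads 6.3% at that time, 0.600 of theta's reading.

We suppose that each impurity removes one free catalyst for good. The flask then keeps 25.0 µM of working catalyst, W, the charge of free catalyst less the charge of impurity. Delta keeps 12.0 µM, less than the flask, and a rate proportional to W puts delta at 0.480 of theta, or 5.04%. With a scatter of 1 percentage point, the delta reading stands a little above that, so delta ends behind the flask with a margin that the readings fix only roughly.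

At 500 µM our reckoning gives 475 µM of working catalyst, a factor W2/W of 19.0, assuming first order in catalyst, which no run tests. No run varies the coupling partner either, so there we have only a guess. The forecast gives 1.4 for the doubled coupling partner and 15 for the catalyst, the latter lower than our factor; for the catalyst it reckons “roughly 18-fold if first order, or about 4.4-fold if half order”.

The simulation gives 1.50 for the doubled coupling partner and 19.1 for the catalyst, beside our 19.0.

    catalyst intermediate C → free catalyst + target (k = 36.0 s⁻¹)
    catalyst intermediate B ⇌ catalyst intermediate C (K = 0.880, k = 230 s⁻¹)
    free catalyst + impurity → spent catalyst B (k = 12000 M⁻¹ s⁻¹)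
    starting material + catalyst intermediate A → catalyst intermediate B (k = 27.0 M⁻¹ s⁻¹)
    coupling partner + free catalyst ⇌ catalyst intermediate A (K = 3.80 M⁻¹, k = 14.0 M⁻¹ s⁻¹)
    catalyst intermediate C → spent catalyst A (k = 3.60 × 10⁻⁴ s⁻¹)

In the flask, a free catalyst lasts 0.0556 min against the impurity as charged, far shorter than the 16.6 min needed to reach 20% conversion. In the flask at 0.800 min the impurity stands at 0% and spent catalyst B at 50.0% of the catalyst charged, leaving W/charge = 50.0%, and at 80.0 min spent catalyst B still stands at 50.0%.

The numbers in the tables were computed from invented constants; noise was put on by code.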